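**Assumption:** 3-(4-methylphenyl)propanoic acid and 4-methoxybenzoyl chloride are taken as commercial; the target is treated as jaeschkeanadiol 4-O-(4-methoxybenzoate), (3R,3aS,4S,8aR) in azulene numbering, which is what the given SMILES encodes.

## Retrosynthetic overview

1. Ester C–O bond last: target ⇒ jaeschkeanadiol + 4-methoxybenzoyl chloride.
2. Ring-hydroxyl and the trisubstituted alkene ⇒ a cyclohepta-1,3-diene, via singlet-oxygen [4+2] and reductive allylic transposition.
3. Isopropyl carbinol ⇒ cyclopentanone + i-Pr–Ce; angular CH3 and trans ring fusion ⇒ asymmetric conjugate methylation/protonation of an achiral bicyclic trienone.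
4. The trienone ⇒ intramolecular Buchner ring expansion of a p-tolyl diazoketone: the benzene ring becomes the seven-membered ring and the five-membered ring closes in the same step.

## Route

**Step 1**
Reactants: 1, 3-(4-methylphenyl)propanoic acid
Product: 2, 1-diazo-4-(4-methylphenyl)butan-2-one
Conditions: (COCl)2, cat. DMF, CH2Cl2, rt; then TMSCHN2 (2.2 equiv), MeCN–THF, 0 °C
Reagents that add atoms: trimethylsilyldiazomethane, C[Si](C)(C)C=[N+]=[N-]
Why: Acid chloride formation followed by acylation of TMS-diazomethane (Arndt–Eistert-type diazoketone synthesis); no stereocentre.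

**Step 2**
Reactants: 2, 1-diazo-4-(4-methylphenyl)butan-2-one
Product: 3, 6-methyl-3,4-dihydroazulen-1(2H)-one (achiral cross-conjugated trienone)
Conditions: Rh2(OAc)4 (1 mol %), CH2Cl2, reflux, slow addition; then Et3N, rt
Reagents that add atoms: none
Why: Intramolecular Buchner reaction (Rh-carbenoid arene cyclopropanation, then norcaradiene-to-cycloheptatriene electrocyclic opening) forms both rings and places the aryl methyl at C6; Et3N moves the 8a-H into conjugation (Scott/McKervey azulenone synthesis).

**Step 3**
Reactants: 3, 6-methyl-3,4-dihydroazulen-1(2H)-one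
Product: 4, (3aR,8aR)-3a,6-dimethyl-3,3a,4,8a-tetrahydroazulen-1(2H)-one (trans-fused: 3a-CH3 and 8a-H anti; 5,7-diene)
Conditions: Me3Al (2 equiv), Cu(OTf)2 (5 mol %), chiral sulfonate-NHC–Ag complex (2.5 mol %, enantiomer chosen for 3aR), THF, −78 → −15 °C; then BHT, −78 °C, cold pH 7 buffer; used crude
Reagents that add atoms: trimethylaluminium, C[Al](C)C
Why: Proposed new method: Cu–NHC-catalysed asymmetric conjugate addition of Me3Al to a fully substituted cyclopentenone. The closest known reactions are Cu-catalysed ACA of Me3Al to β-substituted cyclopentenones (quaternary centres) and stoichiometric Me2CuLi additions to ring-fusion enones. Only C3a is conjugated to the carbonyl (the diene is cross-conjugated), so methyl adds there and the catalyst selects the enantiotopic face (3aR). Kinetic α-protonation of the aluminium trienolate anti to the new axial methyl is expected to give the trans 8a-H.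

**Step 4**
Reactants: 4, (3aR,8aR)-3a,6-dimethyl-3,3a,4,8a-tetrahydroazulen-1(2H)-one
Product: 5, (3R,3aR,8aR)-3-isopropyl-6,8a-dimethyl-1,2,3,3a,8,8a-hexahydroazulen-3-ol (4,6-diene; OH cis to the angular CH3)
Conditions: i-PrLi, CeCl3, THF, −78 °C
Reagents that add atoms: isopropyllithium, CC(C)[Li]
Why: Organocerium (Imamoto) 1,2-addition avoids enolisation of the doubly activated α-H; the nucleophile enters the carbonyl face syn to H-8a, anti to the 3a-methyl and the C8a–C8 bond, which sets the carbinol as 3R.

**Step 5**
Reactants: 5, (3R,3aR,8aR)-3-isopropyl-6,8a-dimethyl-1,2,3,3a,8,8a-hexahydroazulen-3-ol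
Product: 6, (3R,3aS,4S,7S,8aR)-3-isopropyl-6,8a-dimethyl-1,2,3,3a,4,7,8,8a-octahydroazulene-3,4,7-triol (cis-4,7-diol on the face of H-3a; C5=C6)
Conditions: O2, hν, TPP (cat.), CH2Cl2–MeOH, −78 °C; then thiourea, MeOH, rt
Reagents that add atoms: dioxygen, O=O
Why: Singlet-oxygen [4+2] cycloaddition to the s-cis diene on the face of H-3a, anti to the axial 8a-methyl and the 3-OH, then thiourea O–O reduction gives the cis-ene-1,4-diol and sets C4 as S.

**Step 6**
Reactants: 6, the 3,4,7-triol
Product: 7, (3R,3aS,4S,8aR)-3-isopropyl-6,8a-dimethyl-1,2,3,3a,4,5,8,8a-octahydroazulene-3,4-diol (jaeschkeanadiol)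
Conditions: 2-nitrobenzenesulfonylhydrazide (NBSH), PPh3, DEAD, THF, −30 °C → rt
Reagents that add atoms: none
Why: Myers reductive 1,3-transposition: Mitsunobu displacement occurs at the less hindered allylic C7–OH (C4–OH sits next to the ring-fusion CH flanked by two quaternary carbons); retro-ene loss of N2 from the allylic diazene delivers H to C5 and moves the alkene to C6=C7, with no change at the existing stereocentres.

**Step 7**
Reactants: 7, jaeschkeanadiol; 8, 4-methoxybenzoyl chloride
Product: 9, (3R,3aS,4S,8aR)-3-hydroxy-3-isopropyl-6,8a-dimethyl-1,2,3,3a,4,5,8,8a-octahydroazulen-4-yl 4-methoxybenzoate (target)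
Conditions: 8, DMAP, Et3N, CH2Cl2, 0 °C → rt
Reagents that add atoms: 4-methoxybenzoyl chloride (8), COc1ccc(cc1)C(Cl)=O
Why: DMAP-catalysed acylation; only the secondary C4–OH reacts, the tertiary C3–OH is inert.

## Compound list

1 | 3-(4-methylphenyl)propanoic acid | Cc1ccc(CCC(=O)O)cc1 | starting material
2 | 1-diazo-4-(4-methylphenyl)butan-2-one | Cc1ccc(CCC(=O)C=[N+]=[N-])cc1 | intermediate
3 | 6-methyl-3,4-dihydroazulen-1(2H)-one | O=C1CCC2=C1C=CC(C)=CC2 | intermediate
4 | (3aR,8aR)-3a,6-dimethyl-3,3a,4,8a-tetrahydroazulen-1(2H)-one | C1=CC(C)=CC[C@@]2(C)CCC(=O)[C@H]12 | intermediate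
5 | (3R,3aR,8aR)-3-isopropyl-6,8a-dimethyl-1,2,3,3a,8,8a-hexahydroazulen-3-ol | C1=CC(C)=CC[C@@]2(C)CC[C@@](O)(C(C)C)[C@H]12 | intermediate
6 | (3R,3aS,4S,7S,8aR)-3-isopropyl-6,8a-dimethyl-1,2,3,3a,4,7,8,8a-octahydroazulene-3,4,7-triol | O[C@H]1C=C(C)[C@@H](O)C[C@@]2(C)CC[C@@](O)(C(C)C)[C@H]12 | intermediate
7 | (3R,3aS,4S,8aR)-3-isopropyl-6,8a-dimethyl-1,2,3,3a,4,5,8,8a-octahydroazulene-3,4-diol (jaeschkeanadiol) | O[C@H]1CC(C)=CC[C@@]2(C)CC[C@@](O)(C(C)C)[C@H]12 | intermediate
8 | 4-methoxybenzoyl chloride | COc1ccc(cc1)C(Cl)=O | starting material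
9 | (3R,3aS,4S,8aR)-3-hydroxy-3-isopropyl-6,8a-dimethyl-1,2,3,3a,4,5,8,8a-octahydroazulen-4-yl 4-methoxybenzoate | COc1ccc(C(=O)O[C@H]2CC(C)=CC[C@@]3(C)CC[C@@](O)(C(C)C)[C@H]23)cc1 | target

## Summary

Total steps: 7. Longest linear sequence: 7 (1 → 9).

Steps most likely to fail, each with a fallback:

1. **Step 3.** The enone is fully substituted, so it may be unreactive or give low ee, and the protonation may not give the trans fusion cleanly. Fallback: CBS reduction of 3 (α-substituted cyclopentenone), hydroxyl-directed Simmons–Smith cyclopropanation of the ring-fusion alkene, reoxidation, then SmI2 (or Li/NH3) opening of the exocyclic cyclopropane bond to reveal the angular methyl and the same enolate (+3 steps).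
2. **Step 4.** Ketone 4 has a doubly activated ring-fusion H, so enolisation, epimerisation or drift into conjugation may compete with addition. Fallback: change the order — trap the step-3 enolate as its TMS enol ether, carry out the singlet-oxygen/thiourea sequence first so that the ring-fusion H is no longer allylic, then unmask the ketone and add i-PrCeCl2 under chelation by the β-alkoxide.
3. **Step 6.** Both secondary alcohols are allylic; activation at C4–OH would put the alkene in the wrong place. Fallback: treat the step-5 endoperoxide with PPh3 to give the 4,5-epoxy-6-ene by syn-SN2′ collapse, then Pd(0)/HCO2H–Et3N hydrogenolysis (Tsuji–Shimizu), which delivers hydride to the epoxide-bearing allylic carbon and gives the same homoallylic alcohol 7.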